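**Retrosynthetic overview**

1. The target is cut back to the bicyclic vinylogous methyl ester 16 (C3 acylation, then O-demethylation), and 16 to the C7-methylidene bicycle 13 (hydroboration on the exo face, then B-alkyl Suzuki–Miyaura coupling gives the 7-endo prenyl group).
2. 13 comes from the acyclic acid chloride 12 in one palladium zipper: C9–C5 (ring A, 6-exo acylpalladation), then C6–C7 (ring B, 6-exo alkene insertion), ended by β-hydride loss at C7.
3. Enabling feature: the C9 ketone lies between the quaternary carbons C1 and C5, and C5 carries only CH3 and C6H2 outside ring A. An isopropenyl group on C4 therefore takes the acyl group at C5 and leaves palladium on C6 with no β-hydrogen. C7 has one hydrogen, so the cascade ends as an exocyclic methylene.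
4. 12 comes from enol lactone 10, a temporary pyranone ring opened by methoxide. Its quaternary stereocentre (C1 of the target) is set by an enantioselective Claisen rearrangement of the 4-prenyloxypyranone 9.
5. Ring order: pyranone (temporary, from dioxinone 1 and methacryloyl chloride 2), then ring A, then ring B.

Key step: step 8

Remark: the enolised β-triketone of the target is a set of fast-exchanging tautomers; the route aims at the constitution and the (1R,5R,7R) configuration of the tautomer drawn in the given SMILES.

**Route**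

Step 1
Reactants: 1 2,2,6-trimethyl-4H-1,3-dioxin-4-one; 2 methacryloyl chloride
Product: 3 2,2-dimethyl-6-(3-methyl-2-oxobut-3-en-1-yl)-4H-1,3-dioxin-4-one
Conditions: LDA (2.1 equiv), 1 (2.1 equiv), THF, −78 °C; then 2 (1.0 equiv), −78 °C; aq. NH4Cl
Reagents that add atoms: none
Why: Vinylogous (γ) C-acylation of the lithium dienolate of 1 by the acid chloride, a standard way to 6-(2-oxoalkyl)dioxinones; the second equivalent of dienolate takes up the acidic proton of the product.

Step 2
Reactants: 3 2,2-dimethyl-6-(3-methyl-2-oxobut-3-en-1-yl)-4H-1,3-dioxin-4-one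
Product: 5 4-hydroxy-6-(prop-1-en-2-yl)-2H-pyran-2-one, via acylketene 4 (not isolated)
Conditions: toluene, 110 °C
Reagents that add atoms: none
Why: Thermal retro-hetero-Diels–Alder loss of acetone gives the acylketene, whose enolised side-chain ketone adds to the ketene carbon to close the 4-hydroxy-2-pyranone (the usual dioxinone-to-pyranone conversion).

Step 3
Reactants: 5 4-hydroxy-6-(prop-1-en-2-yl)-2H-pyran-2-one; 6 3-methylbut-2-en-1-yl acetate (prenyl acetate)
Product: 7 4-hydroxy-3-(3-methylbut-2-en-1-yl)-6-(prop-1-en-2-yl)-2H-pyran-2-one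
Conditions: Pd(PPh3)4 (5 mol %), Et3N (1.1 equiv), THF, 50 °C
Reagents that add atoms: none
Why: Tsuji–Trost allylation in which the soft pyranone anion attacks the unsubstituted terminus of the 1,1-dimethylallyl complex of divalent palladium through C3; any O-prenyl ether is re-ionised by zerovalent palladium and funnelled to the C-alkylated product.

Step 4
Reactants: 7 4-hydroxy-3-(3-methylbut-2-en-1-yl)-6-(prop-1-en-2-yl)-2H-pyran-2-one; 8 3-methylbut-2-en-1-ol (prenol)
Product: 9 4-[(3-methylbut-2-en-1-yl)oxy]-3-(3-methylbut-2-en-1-yl)-6-(prop-1-en-2-yl)-2H-pyran-2-one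
Conditions: PPh3, DIAD, THF, 0 °C → rt
Reagents that add atoms: none
Why: Mitsunobu O-alkylation of the acidic 4-hydroxy group (SN2 at the primary allylic carbon) gives the allyl vinyl ether needed for the [3,3] shift.

Step 5
Reactants: 9 4-[(3-methylbut-2-en-1-yl)oxy]-3-(3-methylbut-2-en-1-yl)-6-(prop-1-en-2-yl)-2H-pyran-2-one
Product: 10 (3S)-3-(2-methylbut-3-en-2-yl)-3-(3-methylbut-2-en-1-yl)-6-(prop-1-en-2-yl)-2H-pyran-2,4(3H)-dione
Conditions: C2-symmetric chiral N,N'-bis[2-(2-phenylpyrrol-1-yl)cyclohexyl]guanidinium tetrakis[3,5-bis(trifluoromethyl)phenyl]borate (20 mol %; the catalyst enantiomer that gives (S)-10), hexanes–toluene, 40 °C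
Reagents that add atoms: none
Why: Catalytic enantioselective Claisen rearrangement of an ester-substituted allyl vinyl ether: the guanidinium ion hydrogen-bonds to the ether oxygen and the lactone carbonyl, lowers the barrier of the chair [3,3] shift and differentiates the two faces of C3, so the 2-methylbut-3-en-2-yl group is delivered to C3 with dearomatisation and the quaternary centre (C1 of the target) is set as S.

Step 6
Reactants: 10 (3S)-3-(2-methylbut-3-en-2-yl)-3-(3-methylbut-2-en-1-yl)-6-(prop-1-en-2-yl)-2H-pyran-2,4(3H)-dione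
Product: 11 sodium (2S,4E)-5-methoxy-6-methyl-2-(2-methylbut-3-en-2-yl)-2-(3-methylbut-2-en-1-yl)-3-oxohepta-4,6-dienoate
Conditions: NaOMe (1.05 equiv), MeOH, 0 → 40 °C; evaporate; dry by toluene azeotrope
Reagents that add atoms: sodium methoxide, [Na+].[O-]C
Why: Addition–elimination at C6 of the pyranone (vinylogous acyl substitution): methoxide adds to the unhindered enol-ether carbon and expels the carboxylate, the lactone carbonyl being screened by the two adjacent quaternary carbons, and reversible methoxide addition equilibrates the enol ether to the more stable E isomer, in which the ketone and the isopropenyl group are cis; the stereocentre is not touched.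

Step 7
Reactants: 11 sodium (2S,4E)-5-methoxy-6-methyl-2-(2-methylbut-3-en-2-yl)-2-(3-methylbut-2-en-1-yl)-3-oxohepta-4,6-dienoate
Product: 12 (2S,4E)-5-methoxy-6-methyl-2-(2-methylbut-3-en-2-yl)-2-(3-methylbut-2-en-1-yl)-3-oxohepta-4,6-dienoyl chloride
Conditions: (COCl)2 (1.05 equiv), DMF (cat.), CH2Cl2, −20 → 0 °C; filter; concentrate; use at once
Reagents that add atoms: oxalyl chloride, ClC(=O)C(Cl)=O
Why: Conversion of the carboxylate salt into the acid chloride by the Vilsmeier-type chloroiminium activator under neutral conditions, which avoids the free, decarboxylation-prone β-keto acid.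

Step 8
Reactants: 12 (2S,4E)-5-methoxy-6-methyl-2-(2-methylbut-3-en-2-yl)-2-(3-methylbut-2-en-1-yl)-3-oxohepta-4,6-dienoyl chloride
Product: 13 (1S,5R)-4-methoxy-5,8,8-trimethyl-7-methylidene-1-(3-methylbut-2-en-1-yl)bicyclo[3.3.1]non-3-ene-2,9-dione
Conditions: Pd2(dba)3 (2.5 mol %), P(2-furyl)3 (10 mol %), 1,2,2,6,6-pentamethylpiperidine (2 equiv), toluene–MeCN (0.01 M), 45 °C, argon
Reagents that add atoms: none
Why: Oxidative addition of zerovalent palladium into the C–Cl bond of 12 gives an acyl complex of divalent palladium at C9, which adds across the isopropenyl C5=C6 bond in the 6-exo-trig mode (C9 to the internal carbon C5, palladium to C6), closing ring A and leaving a neopentyl-type alkylpalladium with no β-hydrogen; this inserts the vinyl group of the C8 arm, again 6-exo-trig (C6 to C7, palladium to the terminal CH2), closing ring B, and β-hydride elimination of the single C7–H releases the exocyclic methylene while the amine takes up HCl and returns the catalyst. The closest known reaction types are the cyclic acylpalladation of alkenes by acylpalladium species made from acid chlorides and the zipper Mizoroki–Heck cascades that run through neopentylpalladium intermediates formed by exo attack at the substituted carbon of methacryl-type alkenes. The only new stereocentre, quaternary C5, is controlled by the fixed C1 centre: in the four-centre insertion the C6–Pd terminus must point away from the forming ring (pseudo-equatorial) and the bulky tert-alkyl C8 arm on C1 also takes the pseudo-equatorial site, so C6 and the arm end up cis, and inversion of the flat ring A then brings both axial for the second closure, which the vinyl group can assist by chelating palladium. The step needs exo and not 7-endo acylpalladation (secured by ring size and by the unsubstituted palladium-bearing terminus), retention of CO (mild temperature, fast intramolecular insertion) and inertness of the trisubstituted prenyl and enol-ether double bonds, which insert far more slowly than the monosubstituted vinyl group.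

Step 9
Reactants: 13 (1S,5R)-4-methoxy-5,8,8-trimethyl-7-methylidene-1-(3-methylbut-2-en-1-yl)bicyclo[3.3.1]non-3-ene-2,9-dione; 14 1-bromo-2-methylprop-1-ene
Product: 16 (1S,5R,7R)-4-methoxy-5,8,8-trimethyl-1,7-bis(3-methylbut-2-en-1-yl)bicyclo[3.3.1]non-3-ene-2,9-dione, via alkylborane 15 (not isolated)
Conditions: 9-BBN-H (1.5 equiv), THF, 0 °C → rt; then 14 (2 equiv), Pd(dppf)Cl2 (5 mol %), AsPh3 (10 mol %), Cs2CO3 (3 equiv), DMF–H2O, 50 °C
Reagents that add atoms: 9-borabicyclo[3.3.1]nonane, B1C2CCCC1CCC2 (its boron unit is present in 15 only; 16 keeps one H from it)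
Why: Hydroboration by 9-BBN-H takes the 1,1-disubstituted C7=CH2 in preference to the trisubstituted prenyl and enol-ether double bonds and delivers boron to CH2 and hydrogen to C7 from the exo (convex) face, the endo face being screened by ring A, so the CH2B group ends endo and C7 becomes R; B-alkyl Suzuki–Miyaura coupling with the alkenyl bromide then completes the prenyl group with retention.

Step 10
Reactants: 16 (1S,5R,7R)-4-methoxy-5,8,8-trimethyl-1,7-bis(3-methylbut-2-en-1-yl)bicyclo[3.3.1]non-3-ene-2,9-dione; 17 2-methylpropanoyl chloride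
Product: 18 (1R,5R,7R)-4-methoxy-5,8,8-trimethyl-1,7-bis(3-methylbut-2-en-1-yl)-3-(2-methylpropanoyl)bicyclo[3.3.1]non-3-ene-2,9-dione
Conditions: LiTMP (1.6 equiv), THF, −78 °C; then 17 (2 equiv), −78 → −40 °C
Reagents that add atoms: none
Why: Deprotonation of the vinylic C3–H of the vinylogous ester by the hindered lithium amide (both bridgeheads are quaternary, so nothing else is acidic) and C-acylation of the alkenyllithium by the acid chloride, the standard C3 acylation of bicyclic vinylogous esters of this type.

Step 11
Reactants: 18 (1R,5R,7R)-4-methoxy-5,8,8-trimethyl-1,7-bis(3-methylbut-2-en-1-yl)-3-(2-methylpropanoyl)bicyclo[3.3.1]non-3-ene-2,9-dione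
Product: 19 (1R,5R,7R)-4-hydroxy-5,8,8-trimethyl-1,7-bis(3-methylbut-2-en-1-yl)-3-(2-methylpropanoyl)bicyclo[3.3.1]non-3-ene-2,9-dione
Conditions: LiOH (5 equiv), 1,4-dioxane–H2O, 90 °C; then 1 M HCl
Reagents that add atoms: lithium hydroxide, [Li+].[OH-]
Why: Hydroxide addition–elimination at C4 of the doubly activated vinylogous ester releases methanol and, after acidification, the enolised β-triketone; no stereocentre can epimerise (C1 and C5 are quaternary, C7 is not α to a carbonyl).

**Compound list**

1 | 2,2,6-trimethyl-4H-1,3-dioxin-4-one | CC1=CC(=O)OC(C)(C)O1 | starting material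
2 | methacryloyl chloride | CC(=C)C(Cl)=O | starting material
3 | 2,2-dimethyl-6-(3-methyl-2-oxobut-3-en-1-yl)-4H-1,3-dioxin-4-one | CC(=C)C(=O)CC1=CC(=O)OC(C)(C)O1 | intermediate
4 | 6-methyl-3,5-dioxohepta-1,6-dien-1-one (acylketene, not isolated) | CC(=C)C(=O)CC(=O)C=C=O | intermediate
5 | 4-hydroxy-6-(prop-1-en-2-yl)-2H-pyran-2-one | CC(=C)C1=CC(O)=CC(=O)O1 | intermediate
6 | 3-methylbut-2-en-1-yl acetate (prenyl acetate) | CC(C)=CCOC(C)=O | starting material
7 | 4-hydroxy-3-(3-methylbut-2-en-1-yl)-6-(prop-1-en-2-yl)-2H-pyran-2-one | CC(=C)C1=CC(O)=C(CC=C(C)C)C(=O)O1 | intermediate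
8 | 3-methylbut-2-en-1-ol (prenol) | CC(C)=CCO | starting material
9 | 4-[(3-methylbut-2-en-1-yl)oxy]-3-(3-methylbut-2-en-1-yl)-6-(prop-1-en-2-yl)-2H-pyran-2-one | CC(=C)C1=CC(OCC=C(C)C)=C(CC=C(C)C)C(=O)O1 | intermediate
10 | (3S)-3-(2-methylbut-3-en-2-yl)-3-(3-methylbut-2-en-1-yl)-6-(prop-1-en-2-yl)-2H-pyran-2,4(3H)-dione | CC(C)=CC[C@]1(C(C)(C)C=C)C(=O)C=C(C(C)=C)OC1=O | intermediate
11 | sodium (2S,4E)-5-methoxy-6-methyl-2-(2-methylbut-3-en-2-yl)-2-(3-methylbut-2-en-1-yl)-3-oxohepta-4,6-dienoate | [Na+].[O-]C(=O)[C@](CC=C(C)C)(C(=O)/C=C(OC)\C(C)=C)C(C)(C)C=C | intermediate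
12 | (2S,4E)-5-methoxy-6-methyl-2-(2-methylbut-3-en-2-yl)-2-(3-methylbut-2-en-1-yl)-3-oxohepta-4,6-dienoyl chloride | ClC(=O)[C@](CC=C(C)C)(C(=O)/C=C(OC)\C(C)=C)C(C)(C)C=C | intermediate
13 | (1S,5R)-4-methoxy-5,8,8-trimethyl-7-methylidene-1-(3-methylbut-2-en-1-yl)bicyclo[3.3.1]non-3-ene-2,9-dione | C=C1C[C@@]2(C)C(=O)[C@](CC=C(C)C)(C(=O)C=C2OC)C1(C)C | intermediate
14 | 1-bromo-2-methylprop-1-ene | CC(C)=CBr | starting material
15 | alkylborane of 13: 9-borabicyclo[3.3.1]nonan-9-yl on the former exocyclic CH2, which sits endo on C7 (7R), C7–H exo (not isolated) | C(B1C2CCCC1CCC2)[C@@H]1C[C@@]2(C)C(=O)[C@](CC=C(C)C)(C(=O)C=C2OC)C1(C)C | intermediate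
16 | (1S,5R,7R)-4-methoxy-5,8,8-trimethyl-1,7-bis(3-methylbut-2-en-1-yl)bicyclo[3.3.1]non-3-ene-2,9-dione | CC(C)=CC[C@@H]1C[C@@]2(C)C(=O)[C@](CC=C(C)C)(C(=O)C=C2OC)C1(C)C | intermediate
17 | 2-methylpropanoyl chloride | CC(C)C(Cl)=O | starting material
18 | (1R,5R,7R)-4-methoxy-5,8,8-trimethyl-1,7-bis(3-methylbut-2-en-1-yl)-3-(2-methylpropanoyl)bicyclo[3.3.1]non-3-ene-2,9-dione | CC(C)=CC[C@@H]1C[C@@]2(C)C(=O)[C@](CC=C(C)C)(C(=O)C(C(=O)C(C)C)=C2OC)C1(C)C | intermediate
19 | (1R,5R,7R)-4-hydroxy-5,8,8-trimethyl-1,7-bis(3-methylbut-2-en-1-yl)-3-(2-methylpropanoyl)bicyclo[3.3.1]non-3-ene-2,9-dione | CC(C)=CC[C@@H]1C[C@@]2(C)C(=O)[C@](CC=C(C)C)(C(=O)C(C(=O)C(C)C)=C2O)C1(C)C | target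

Total step count: 11. Longest linear sequence: 11 steps (from 1).

**Steps most likely to fail**

1. Step 8 (key step). What may go wrong:
   - loss of carbon monoxide from the acyl complex before the first insertion, leading to a palladium enolate at C1 and diene formation;
   - closure of ring A with C6 trans to the C8 arm, after which the alkylpalladium cannot reach the vinyl group;
   - migration of the exocyclic double bond into ring B by re-addition of palladium hydride;
   - chloride-promoted loss of chloromethane from 12 with return to lactone 10.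

   Fallback: it sets out from 11, which is acylated with pivaloyl chloride (CH2Cl2, 0 °C) to the mixed anhydride 2,2-dimethylpropanoic (2S,4E)-5-methoxy-6-methyl-2-(2-methylbut-3-en-2-yl)-2-(3-methylbut-2-en-1-yl)-3-oxohepta-4,6-dienoic anhydride F1. The zipper is then started by oxidative addition of zerovalent palladium into the C(acyl)–O bond of the anhydride (Pd(OAc)2, P(4-MeOC6H4)3, THF, 60 °C, no amine). This changes the acyl donor and the bond that palladium breaks: the chelating pivalate fills the site needed for CO extrusion, takes up the hydride at the end as pivalic acid, and no chloride is present to demethylate the enol ether. The fallback comes back to the route at 13.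

2. Step 5. What may go wrong: low enantioselectivity or low rate in a rearrangement that breaks the pyranone aromaticity and joins two quaternary carbons, with ionisation and [1,3] shift as background paths.

   Fallback: it sets out from 5 and reverses the order of the two C–C bond formations at C3. Mitsunobu etherification of 5 with 8 (PPh3, DIAD, THF) gives 4-[(3-methylbut-2-en-1-yl)oxy]-6-(prop-1-en-2-yl)-2H-pyran-2-one F2. Thermal Claisen rearrangement (toluene, 120 °C), here rearomatising, gives 4-hydroxy-3-(2-methylbut-3-en-2-yl)-6-(prop-1-en-2-yl)-2H-pyran-2-one F3. The stereocentre is then set by an enantioselective Tsuji–Trost prenylation of F3 with 6 (Pd2(dba)3, the enantiomer of N,N'-bis[2-(diphenylphosphino)benzoyl]cyclohexane-1,2-diamine that gives (S)-10, Et3N, CH2Cl2), in which the chiral ligand pocket selects the face of the pyranone anion. The fallback comes back to the route at 10.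

3. Step 6. What may go wrong: attack of methoxide at the lactone carbonyl (acyl transfer to a methyl ester and a β-diketonate) in place of C6, or an unfavourable E/Z ratio of the enol ether.

**Further compounds**

F1 | step 8 | 2,2-dimethylpropanoic (2S,4E)-5-methoxy-6-methyl-2-(2-methylbut-3-en-2-yl)-2-(3-methylbut-2-en-1-yl)-3-oxohepta-4,6-dienoic anhydride | CC(C)(C)C(=O)OC(=O)[C@](CC=C(C)C)(C(=O)/C=C(OC)\C(C)=C)C(C)(C)C=C
F2 | step 5 | 4-[(3-methylbut-2-en-1-yl)oxy]-6-(prop-1-en-2-yl)-2H-pyran-2-one | CC(=C)C1=CC(OCC=C(C)C)=CC(=O)O1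
F3 | step 5 | 4-hydroxy-3-(2-methylbut-3-en-2-yl)-6-(prop-1-en-2-yl)-2H-pyran-2-one | CC(=C)C1=CC(O)=C(C(C)(C)C=C)C(=O)O1
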